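**Retrosynthetic overview**

1. Core numbering used here: bicyclo[3.2.1]octane C1 (bridgehead carrying the cyclopentane CH2), C2 and C4 (ring carbonyls), C3 (prenyl and isobutyryl), C5 (methyl bridgehead), C6H2–C7H (two-carbon bridge), C8 (bridging carbonyl). The strategy rests on this feature: C1–C2–C3–C4–C5–C8 is a fully substituted phloroglucinol ring, the C7–C6 bridge is the vinyl end of a CH2–CH(C=O)–CMe2–CH=CH2 chain on C1, and the acetyl carbon lies cis to C2 on the cyclopentane, so it can be held on the C2 oxygen as a six-membered aryl lactone.
2. Late disconnections: C3–prenyl (allylic alkylation, last) and acetyl C–CH3 (thioester plus methylzinc), leading back to the bridged enol lactone 17.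
3. Key disconnection: C1–C7 and C5–C6 together, by an oxidative dearomative formal [5+2] annulation of the aromatic dihydrocoumarin 16 with its own vinyl group.
4. 16 comes from an auxiliary-controlled aldol union of benzaldehyde 5 with imide 9, benzylic deoxygenation, lactonisation, C8 acylation and demethylation.
5. Ring order: the lactone tether is closed on the arene first; the key step then closes the gem-dimethylcyclopentane and, directly after it, the five-membered ring of the bicyclo[3.2.1]octane; the lactone is opened afterwards and no ring is made later.

Key step: step 10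

Assumption: the enolised triketones 18 and 19 (and the enol in F1) are drawn as one tautomer and treated as single compounds.

**Step 1**
Reactants: 1 2,6-dimethoxytoluene
Product: 3 3,5-dimethoxy-4-methylphenol, via aryl pinacol boronate 2 (not isolated)
Conditions: [Ir(OMe)(cod)]2 (cat.), dtbpy (cat.), HBpin, THF, 80 °C; then 30% H2O2, aq. NaOH, 0 °C
Reagents that add atoms: hydrogen peroxide, OO
Why: Iridium-catalysed C–H borylation is governed by sterics and should take the one ring C–H without an ortho substituent (para to the methyl group), after which alkaline peroxide oxidation of the C–B bond gives the phenol.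

**Step 2**
Reactants: 3 3,5-dimethoxy-4-methylphenol
Product: 4 6-hydroxy-2,4-dimethoxy-3-methylbenzaldehyde
Conditions: MgCl2, Et3N, (CH2O)n, MeCN, reflux; aq. HCl
Reagents that add atoms: formaldehyde (as paraformaldehyde), C=O
Why: Casnati–Skattebøl ortho-formylation through the magnesium phenoxide delivers formaldehyde only ortho to the hydroxyl group, and the two ortho positions are equivalent by symmetry.

**Step 3**
Reactants: 4 6-hydroxy-2,4-dimethoxy-3-methylbenzaldehyde
Product: 5 2,4-dimethoxy-6-(methoxymethoxy)-3-methylbenzaldehyde
Conditions: MOMCl, iPr2NEt, CH2Cl2, 0 °C to rt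
Reagents that add atoms: chloromethyl methyl ether, COCCl
Why: O-Alkylation with MOMCl caps the phenol as an acid-labile acetal, which keeps the future lactone oxygen distinct from the two methyl ethers.

**Step 4**
Reactants: 6 3,3-dimethylpent-4-enoic acid; 7 (R)-4-benzyloxazolidin-2-one
Product: 9 (4R)-4-benzyl-3-(3,3-dimethylpent-4-enoyl)oxazolidin-2-one, via mixed pivalic anhydride 8 (not isolated)
Conditions: PivCl, Et3N, THF, −20 °C; then 7, LiCl, −20 °C to rt
Reagents that add atoms: none
Why: N-Acylation of the oxazolidinone by the mixed pivalic anhydride (LiCl/Et3N variant) should occur at the less hindered, non-pivaloyl carbonyl.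

**Step 5**
Reactants: 9 (4R)-4-benzyl-3-(3,3-dimethylpent-4-enoyl)oxazolidin-2-one; 5 2,4-dimethoxy-6-(methoxymethoxy)-3-methylbenzaldehyde
Product: 11 (4R)-4-benzyl-3-[(2R,3R)-3-hydroxy-3-[2,4-dimethoxy-6-(methoxymethoxy)-3-methylphenyl]-2-(2-methylbut-3-en-2-yl)propanoyl]oxazolidin-2-one, via Z-dibutylboron enolate 10 (not isolated)
Conditions: Bu2BOTf, iPr2NEt, CH2Cl2, 0 °C; then 5, −78 to 0 °C; pH 7 buffer, MeOH, H2O2
Reagents that add atoms: none
Why: Evans boron syn-aldol addition: soft enolisation gives the Z-boron enolate 10, which should react through a closed Zimmerman–Traxler transition state on the enolate face turned away from the auxiliary benzyl group, setting the (2R) α-centre that becomes the acetyl-bearing carbon of the target and a (3R) carbinol centre that is removed in step 6.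

**Step 6**
Reactants: 11 the syn-aldol adduct
Product: 12 (4R)-4-benzyl-3-[(2S)-2-[(6-hydroxy-2,4-dimethoxy-3-methylphenyl)methyl]-3,3-dimethylpent-4-enoyl]oxazolidin-2-one
Conditions: Et3SiH (excess), TFA, CH2Cl2, −20 to 0 °C
Reagents that add atoms: none
Why: Ionic hydrogenation: TFA ionises the benzylic alcohol to a cation stabilised by three ring oxygens that is captured by hydride from Et3SiH, while the same acid cleaves the aryl MOM ether and the silane scavenges the methoxymethyl cation; the α-stereocentre is not part of the cation and should be kept (its descriptor changes to S only through the priority rules).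

**Step 7**
Reactants: 12 the phenol imide
Product: 13 (3S)-5,7-dimethoxy-6-methyl-3-(2-methylbut-3-en-2-yl)chroman-2-one
Conditions: iPr2NEt, DMAP (cat.), toluene, 60 °C
Reagents that add atoms: none
Why: Intramolecular acyl transfer (lactonisation) from the activated N-acyl oxazolidinone to the ortho phenol should close the six-membered aryl lactone and release the auxiliary under base too mild to epimerise C3.

**Step 8**
Reactants: 13 (3S)-5,7-dimethoxy-6-methyl-3-(2-methylbut-3-en-2-yl)chroman-2-one; 14 isobutyryl chloride
Product: 15 (3S)-8-isobutyryl-5,7-dimethoxy-6-methyl-3-(2-methylbut-3-en-2-yl)chroman-2-one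
Conditions: TiCl4, CH2Cl2, −20 to 0 °C
Reagents that add atoms: none
Why: Friedel–Crafts acylation can occur only at C8, the single unsubstituted ring carbon, which is activated by the ortho and para methoxy groups, and the low temperature is chosen to leave the isolated vinyl group untouched.

**Step 9**
Reactants: 15 the 8-isobutyryl dimethyl ether
Product: 16 (3S)-5,7-dihydroxy-8-isobutyryl-6-methyl-3-(2-methylbut-3-en-2-yl)chroman-2-one
Conditions: BBr3, CH2Cl2, −78 to 0 °C; aq. NaHCO3
Reagents that add atoms: none
Why: Lewis acid ether cleavage with BBr3 should remove both methyl groups (the C7 ether helped by chelation to the C8 ketone), while the aryl lactone, whose aryl–oxygen bond offers no site for bromide attack, is expected to survive.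

**Step 10**
Reactants: 16 the key-step precursor
Product: 17 bridged enol lactone of the tricyclic trione (3-isobutyryl-5-methylbicyclo[3.2.1]oct-2-ene-4,8-dione fused at C1–C7 to the gem-dimethylcyclopentane, whose carboxyl carbon is esterified to the C2 enol oxygen)
Conditions: Mn(OAc)3·2H2O (2.5 equiv), degassed AcOH, high dilution, rt to 50 °C, no copper salt
Reagents that add atoms: none
Why: Proposed new method: Mn(OAc)3 should bind the chelating 7-hydroxy-8-acyl unit of 16 and oxidise it by one electron to a phenoxyl radical with spin at C4a, C6 and C8, of which only C4a can reach the alkene, so it adds to the internal vinyl carbon (5-exo-trig, closing the gem-dimethylcyclopentane) and no neopentyl cation is ever required. The primary radical then adds to the methyl-bearing C6 of the 2,4-cyclohexadienone just formed (5-exo-trig, closing the five-membered ring of the bicyclo[3.2.1]octane and turning the old phenol carbon C5 into the bridging ketone), and a second equivalent of trivalent manganese oxidises the resulting oxygen-flanked allyl radical, which loses a proton to give the enol lactone dione 17. The closest known reaction types are the Mn(OAc)3 or PhI(OAc)2/TEMPO 5-exo/5-exo radical cascades of already dearomatised prenylated acylphloroglucinols to bicyclo[3.2.1]octanetriones and the cationic oxidative-dearomatisation [5+2] cycloadditions of phenols with tethered alkenes; what is new is that an intact aromatic ring serves first as radical donor and then as radical acceptor. All three new stereocentres derive from C3 of the lactone: the side chain is tied to one face of the ring so the C4a–C bond can form only there (bridgehead C1, acyl carbon cis to the C2 oxygen), the vinyl CH2 turns away from the lactone bridge so that the radical CH2 lies on the side of the future C8 ketone (ring-fusion C7), and the methyl bridgehead C5 follows from the geometry of the second closure. The step needs facial selectivity on the arene and closure at C6 rather than C8: the lactone gives the first, and its aryl ester oxygen gives the second by fixing the C8=C8a double bond so that attack at C8 would be 5-endo whereas attack at C6 is 5-exo, while the acyl and methyl groups block radical coupling at the other spin-bearing carbons. Copper salts are left out so that the primary radical is not oxidised before it cyclises.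

**Step 11**
Reactants: 17 the bridged enol lactone
Product: 18 S-ethyl thioester of the enolised triketone
Conditions: EtSH, Et3N, CH2Cl2, 0 °C to rt
Reagents that add atoms: ethanethiol, CCS
Why: Thiolysis (acyl transfer) of an enol ester: the lactone is the O-acyl derivative of a cyclic β-triketone and is strained by its bridge, so the thiolate should attack the acyl carbon and release the stabilised triketone enolate without touching the acyl-bearing stereocentre.

**Step 12**
Reactants: 18 the S-ethyl thioester
Product: 19 acetyl tricyclic enolised triketone
Conditions: MeZnI (excess), PdCl2(PPh3)2 (cat.), toluene–THF, rt; aq. NH4Cl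
Reagents that add atoms: methylzinc iodide, C[Zn]I
Why: Fukuyama coupling: zerovalent palladium inserts into the C–S bond of the thioester, and transmetallation with MeZnI followed by reductive elimination gives the methyl ketone, the organozinc being unreactive towards the other ketones (one extra equivalent is consumed by the acidic enol).

**Step 13**
Reactants: 19 the acetyl enolised triketone; 20 prenyl acetate
Product: 21 target CNP0322535.2
Conditions: Pd(PPh3)4 (cat.), Et3N, THF, 50 °C
Reagents that add atoms: none
Why: Tsuji–Trost allylic alkylation: the acidic triketone should attack the prenyl π-allyl palladium complex through its acyl-bearing carbon C3 at the unsubstituted allyl terminus (O-allyl isomers can re-ionise and funnel to the C-alkylated product), and the new quaternary centre is set by approach on the face of the three-carbon bridge that looks towards the C8 carbonyl, away from the C6–C7 bridge with its endo hydrogens.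

**Compound list**

1 | 2,6-dimethoxytoluene | Cc1c(OC)cccc1OC | starting material
2 | aryl pinacol boronate: 2-(3,5-dimethoxy-4-methylphenyl)-4,4,5,5-tetramethyl-1,3,2-dioxaborolane | Cc1c(OC)cc(B2OC(C)(C)C(C)(C)O2)cc1OC | intermediate
3 | 3,5-dimethoxy-4-methylphenol | Cc1c(OC)cc(O)cc1OC | intermediate
4 | 6-hydroxy-2,4-dimethoxy-3-methylbenzaldehyde | O=Cc1c(O)cc(OC)c(C)c1OC | intermediate
5 | 2,4-dimethoxy-6-(methoxymethoxy)-3-methylbenzaldehyde | O=Cc1c(OCOC)cc(OC)c(C)c1OC | intermediate
6 | 3,3-dimethylpent-4-enoic acid | C=CC(C)(C)CC(=O)O | starting material
7 | (R)-4-benzyloxazolidin-2-one | O=C1N[C@H](Cc2ccccc2)CO1 | starting material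
8 | mixed pivalic anhydride: 3,3-dimethylpent-4-enoic pivalic anhydride | C=CC(C)(C)CC(=O)OC(=O)C(C)(C)C | intermediate
9 | (4R)-4-benzyl-3-(3,3-dimethylpent-4-enoyl)oxazolidin-2-one | C=CC(C)(C)CC(=O)N1[C@H](Cc2ccccc2)COC1=O | intermediate
10 | Z-dibutylboron enolate of 9 | C=CC(C)(C)/C=C(\OB(CCCC)CCCC)N1[C@H](Cc2ccccc2)COC1=O | intermediate
11 | syn-aldol adduct: (4R)-4-benzyl-3-[(2R,3R)-3-hydroxy-3-[2,4-dimethoxy-6-(methoxymethoxy)-3-methylphenyl]-2-(2-methylbut-3-en-2-yl)propanoyl]oxazolidin-2-one | O=C(N1[C@H](Cc2ccccc2)COC1=O)[C@H](C(C)(C)C=C)[C@@H](O)c1c(OCOC)cc(OC)c(C)c1OC | intermediate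
12 | (4R)-4-benzyl-3-[(2S)-2-[(6-hydroxy-2,4-dimethoxy-3-methylphenyl)methyl]-3,3-dimethylpent-4-enoyl]oxazolidin-2-one | O=C(N1[C@H](Cc2ccccc2)COC1=O)[C@H](C(C)(C)C=C)Cc1c(O)cc(OC)c(C)c1OC | intermediate
13 | (3S)-5,7-dimethoxy-6-methyl-3-(2-methylbut-3-en-2-yl)chroman-2-one | O=C1Oc2cc(OC)c(C)c(OC)c2C[C@H]1C(C)(C)C=C | intermediate
14 | isobutyryl chloride | CC(C)C(Cl)=O | starting material
15 | (3S)-8-isobutyryl-5,7-dimethoxy-6-methyl-3-(2-methylbut-3-en-2-yl)chroman-2-one | O=C1Oc2c(C(=O)C(C)C)c(OC)c(C)c(OC)c2C[C@H]1C(C)(C)C=C | intermediate
16 | (3S)-5,7-dihydroxy-8-isobutyryl-6-methyl-3-(2-methylbut-3-en-2-yl)chroman-2-one, key-step precursor | O=C1Oc2c(C(=O)C(C)C)c(O)c(C)c(O)c2C[C@H]1C(C)(C)C=C | intermediate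
17 | bridged enol lactone: 3-isobutyryl-5-methylbicyclo[3.2.1]oct-2-ene-4,8-dione fused at C1–C7 to the gem-dimethylcyclopentane, carboxyl carbon on the cyclopentane esterified to the C2 enol oxygen (cis to C2, trans to C8; C7–H cis to C2) | O=C7[C@H]1C[C@]23C(=O)[C@](C)(C[C@@H]2C1(C)C)C(=O)C(C(=O)C(C)C)=C3O7 | intermediate
18 | S-ethyl thioester: as 17 with the lactone opened to C(=O)SEt on the cyclopentane and a free C2 enol | CCSC(=O)[C@H]1C[C@]23C(=O)[C@](C)(C[C@@H]2C1(C)C)C(=O)C(C(=O)C(C)C)=C3O | intermediate
19 | acetyl tricyclic enolised triketone: as 18 with COCH3 in place of C(=O)SEt | CC(=O)[C@H]1C[C@]23C(=O)[C@](C)(C[C@@H]2C1(C)C)C(=O)C(C(=O)C(C)C)=C3O | intermediate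
20 | prenyl acetate | CC(C)=CCOC(C)=O | starting material
21 | target CNP0322535.2: 3-isobutyryl-5-methyl-3-prenylbicyclo[3.2.1]octane-2,4,8-trione fused at C1–C7 to the cyclopentane C1–C7–CMe2–CH(COCH3)–CH2; (1R,3S,5S,7R) with the acetyl-bearing carbon S; prenyl on the C8 side, acetyl cis to C2 | CC(=O)[C@H]1C[C@]23C(=O)[C@](C)(C[C@@H]2C1(C)C)C(=O)[C@](CC=C(C)C)(C(=O)C(C)C)C3=O | target

**Step count**

Total steps: 13. Longest linear sequence: 12 steps (steps 1–3 and 5–13, from 2,6-dimethoxytoluene); step 4 is a one-step side branch.

**Steps most likely to fail**

Step 10. The phenoxyl radical may couple intermolecularly or be oxidised a second time (towards an ortho-quinone methide at the C6 methyl group) faster than it adds to the unactivated, neopentyl-flanked vinyl group, or the primary radical may be quenched before it closes onto C6. The fallback keeps the same two bonds but makes them one after the other by known ionic chemistry; it sets out from 16 and comes back at 17. N-Iodosuccinimide (NaHCO3, MeCN, 0 °C) would be used for an iodocarbocyclisation of the kind known for alkenyl-tethered active methine compounds. The ring carbon C4a of the enolised tricarbonyl should open the iodonium ion at its internal carbon (5-exo, Markovnikov) on the only face the tether allows, giving the dearomatised iodomethyl enol lactone F1 with the CH2I group cis to the C5 ketone. K2CO3 in acetone would then close the second five-membered ring by intramolecular C-alkylation of the C5/C7 diketone enolate at C6, a known way to bridge cyclic 1,3-diketones, and give 17.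

Step 5. Carbon–carbon bond formation between a β-quaternary boron enolate and a di-ortho-substituted, electron-rich aldehyde may be too slow, with reversal of the aldol on work-up. The fallback replaces aldol plus deoxygenation by a direct auxiliary-controlled alkylation; it sets out from 6 and 5 and comes back at 13. Because a chelated sodium enolate is alkylated on the face opposite to that used by the boron aldol, the enantiomeric auxiliary is needed. Acid 6 would be coupled (through the same mixed anhydride 8) with purchased (S)-4-benzyloxazolidin-2-one to the ent-auxiliary imide F2. Aldehyde 5 would be reduced (NaBH4, MeOH) to the benzyl alcohol F3 and converted (CBr4, PPh3, CH2Cl2, 0 °C) into the benzyl bromide F4, used at once without purification. The enolate of F2 (NaHMDS, THF, −78 °C) would be alkylated with F4 anti to the auxiliary benzyl group to give the alkylated imide F5, with the (2S) centre already in place. HCl in MeOH would remove the MOM group to give the phenol imide F6, and iPr2NEt/DMAP in toluene would lactonise it to 13 with release of the auxiliary.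

Step 13. Ionisation of the trisubstituted allylic acetate may be slow, and the ambident triketone anion may bond through oxygen or at the tertiary allyl terminus of the hindered prenyl complex. The fallback introduces the side chain in two stages; it sets out from 19 and comes back at 21. Tsuji–Trost allylation with allyl acetate (Pd(PPh3)4, Et3N, THF) should deliver the smaller allyl group to C3 on the same face, giving the C3-allyl trione F7. Cross-metathesis of F7 with 2-methylbut-2-ene (second-generation Grubbs catalyst, CH2Cl2, 40 °C) would then convert allyl into prenyl and give 21.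

**Further compounds**

F1 | step 10 | dearomatised iodomethyl enol lactone: C4a spiro-linked to the new gem-dimethylcyclopentane, CH2I on the former internal vinyl carbon cis to the C5 ketone, ring as 5-oxo-6-methyl-7-hydroxy-8-isobutyryl dienol lactone | O=C4[C@H]1C[C@]2(C(=O)C(C)=C(O)C(C(=O)C(C)C)=C2O4)[C@H](CI)C1(C)C
F2 | step 5 | (4S)-4-benzyl-3-(3,3-dimethylpent-4-enoyl)oxazolidin-2-one | C=CC(C)(C)CC(=O)N1[C@@H](Cc2ccccc2)COC1=O
F3 | step 5 | [2,4-dimethoxy-6-(methoxymethoxy)-3-methylphenyl]methanol | OCc1c(OCOC)cc(OC)c(C)c1OC
F4 | step 5 | 1-(bromomethyl)-2,4-dimethoxy-6-(methoxymethoxy)-3-methylbenzene | BrCc1c(OCOC)cc(OC)c(C)c1OC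
F5 | step 5 | (4S)-4-benzyl-3-[(2S)-2-[[2,4-dimethoxy-6-(methoxymethoxy)-3-methylphenyl]methyl]-3,3-dimethylpent-4-enoyl]oxazolidin-2-one | O=C(N1[C@@H](Cc2ccccc2)COC1=O)[C@H](C(C)(C)C=C)Cc1c(OCOC)cc(OC)c(C)c1OC
F6 | step 5 | (4S)-4-benzyl-3-[(2S)-2-[(6-hydroxy-2,4-dimethoxy-3-methylphenyl)methyl]-3,3-dimethylpent-4-enoyl]oxazolidin-2-one | O=C(N1[C@@H](Cc2ccccc2)COC1=O)[C@H](C(C)(C)C=C)Cc1c(O)cc(OC)c(C)c1OC
F7 | step 13 | C3-allyl trione: as 21 with allyl in place of prenyl at C3 | CC(=O)[C@H]1C[C@]23C(=O)[C@](C)(C[C@@H]2C1(C)C)C(=O)[C@](CC=C)(C(=O)C(C)C)C3=O
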